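The amounts first: amber and grey both charge 0.20 M of electrophile and 0.950 equiv of protonated nucleophile, and they differ in free base, 1.00 equiv against 1.50 equiv.

| flask | electrophile | free base | protonated nucleophile | remark | time |
|---|---|---|---|---|---|
| birch | 0.20 M | 1 equiv | 1.4 equiv | run made earlier |  |
| elm | 0.10 M | 1 equiv | 0.95 equiv | run made earlier |  |
| amber | 0.20 M | 1.00 equiv | 0.950 equiv |  | 40 h |
| grey | 0.20 M | 1.50 equiv | 0.950 equiv |  | 40 h |

| run | time / h | electrophile / % | target / % |
|---|---|---|---|
| birch | 6.00 | 54.8 | 4.0 |
| birch | 12.0 | 36.4 | 7.8 |
| birch | 20.0 | 24.0 | 10.3 |
| birch | 25.0 | 20.3 | 10.8 |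
| elm | 3.00 | 83.9 | 0.9 |
| elm | 8.00 | 65.5 | 2.6 |
| elm | 15.0 | 49.5 | 4.9 |
| elm | 25.0 | 36.1 | 8.3 |

(each reading ± 0.5 percentage points)

- a species is counted by the electrophile in it: one homo dimer counts as two
- the analysis behind the earlier runs scatters by 0.5 percentage points, standard deviation
- steps under discussion: electrophile + nucleophile -> acid set free + target; nucleophile + acid set free <-> protonated nucleophile; acid set free + free base <-> salt of the base; 2 electrophile -> homo dimer; free base + target -> over-reaction product

1. part of the electrophile that has reacted at the end, amber
2. part of the electrophile that has reacted at the end, grey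
3. what raising the equivalents of free base from its lowest to its highest value here does to the part of the electrophile that has reacted (changes below 5 percentage points count as none) (it rises / no change / it falls)

Of the electrophile gone from birch at its last reading, target holds 13.6%, less than the remainder, so you should look first at the loss that pairs electrophile into homo dimer. That loss goes by the square of c(electrophile), which gives you a cheap number. Birch gives 0.785 L mol⁻¹ h⁻¹ for a lumped loss constant, which is what was charged over what is left, less one, divided by the starting c(electrophile) and the hours; it counts all electrophile lost, whichever way it went.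

Way one takes that value to amber and gives 86.3% reacted. Way two takes elm's 0.708 L mol⁻¹ h⁻¹ and gives 85.0%. Which one cheats? Call starting concentration times hours the dose. Birch at 12.0 h and elm at 25.0 h have had about the same dose, and they hold 36.4% and 36.1%, a gap smaller than the scatter of 0.5 percentage points. So the two runs agree, but within birch the constant climbs, from 0.687 L mol⁻¹ h⁻¹ at 6.00 h through 0.728 L mol⁻¹ h⁻¹ at 12.0 h. Elm reads low because it stopped at a smaller dose, so I take way one. For grey I let target's share grow in step with the free base charge, which gives 87.0%, a change of 0.70 points.

The forecast is a little lower: 85% for amber, 86% for grey, no change. In its words: “Free base acts only by slowly releasing nucleophile and by attacking target, so it should barely touch electrophile loss.”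

The flasks give 87.4% for amber and 88.1% for grey, no change, with a change of 0.72 points.

    electrophile + nucleophile → acid set free + target (k = 0.00196 L mol⁻¹ min⁻¹)
    nucleophile + acid set free ⇌ protonated nucleophile, settled at all times (K = 49.0 L mol⁻¹)
    acid set free + free base ⇌ salt of the base (K = 5640 L mol⁻¹, k = 0.0568 L mol⁻¹ min⁻¹)
    2 electrophile → homo dimer (k = 0.00500 L mol⁻¹ min⁻¹)
    free base + target → over-reaction product (k = 0.00566 L mol⁻¹ min⁻¹)

Amber's own lumped loss constant, which is not the constant of the pairing step, is 0.865 L mol⁻¹ h⁻¹, higher than birch's. The neighbour flask, grey at 0.050 M, takes the early lumped value 0.728 L mol⁻¹ h⁻¹ and is reckoned at 59.3%; it stands at 59.7%. Grey has not come to rest at 40.0 h. At ten times the time, the part reacted goes from 88.1% to >99.9%, over-reaction product climbs from 9.68% to 24.8%, and target falls from 7.45% to 0.735%.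

(Readings and results stem from a simulated flask with constants of no real substance; the scatter is artificial.)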